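Set the zero of the scale by hand before charging more solid base. The dusk run is the asked flask itself, followed so far.

the same everywhere: electrophile 1.5 M
- dusk: nucleophile 1 equiv; solid base 0.80 equiv; the very flask that is asked about, followed so far
- flask: nucleophile 1.00 equiv; solid base 0.800 equiv; time 20 min

- dusk (time / min: target / %, electrophile / %): 0.833: 52.1, 48.3; 2.00: 56.8, 44.5; 4.00: 60.4, 38.6; 10.0: 73.6, 26.3

(scatter of a reading: 0.5 percentage points)

- solid, in amounts per volume of the solution: solid base
- what was read earlier has a scatter of 0.5 percentage points, one standard deviation
- at the start none of the solid base is in solution
- free base is what solid base becomes in solution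

* how much target there is at 20 min, in percent of the electrophile charged
* concentration of free base in solution at 20 min, in percent of saturation

I take it that each target frees one acid and that this acid takes up one nucleophile. If every acid is bound so and none goes to base, nucleophile and electrophile being equal, this count puts target at the even split, 50.0%. The dusk reading of 52.1% at 0.833 min lies near it. Above that zero, each acid taken up by base returns one nucleophile, but the new target frees an acid that binds another nucleophile, so each uptake counts 0.5 target:

target = 50.0% + 0.5 × uptake

The dusk reading at 10.0 min gives the uptake rate, the share of the electrophile charged whose acid base takes up per minute: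

2 × (73.6% − 50.0%) / 10.0 min = 0.0472 /min

By 20 min this rate asks for 94.4%, more than the 0.800 equiv of solid base charged. On my reckoning the solid ends at 16.9 min, and extra solid adds 7.2 percentage points. I keep the charge and expect 90.0%.

The forecast differs: 80.5% and 5%, on the ground “If each turnover consumes one base equivalent”. My number stands above it.

    electrophile + nucleophile → acid set free + target (k = 0.101 /M/s)
    nucleophile + acid set free ⇌ protonated nucleophile, settled at all times (K = 2700 /M)
    acid set free + free base ⇌ salt of the base, settled at all times (K = 1020 /M)
    solid base ⇌ free base, rate k4*(cs4 - [free base]) while solid is left; crystals form when [free base] > cs4 (solubility = 0.990 M, k = 0.00137 /s)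
    2 free base → self-condensation product (k = 0.00631 /M/s)

The flask gives 86.1% and 5.39%, so my reckoning is 3.9 points high. Net turnover to salt of the base up to 20 min is 71.1% of the electrophile charged, below the 0.800 equiv of solid, and the rule on that turnover gives 85.5%. At 0.0472 /min my reckoning leaves 41.0% of the solid at 10.0 min, and the flask then holds 33.8% of it.

For the same flask read at 5.0 min, the rate gives 61.8% target. The computed value is 63.1%.

All runs are calculated from invented constants.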